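Start from the second intermediate, not the open intermediate: reckon how much of it outlasts the early minutes, and the end of the run follows from that.

| setting | Wednesday's | Thursday's | Tuesday's | Friday's | Monday's |
|---|---|---|---|---|---|
| substrate | 0.020 M | 0.030 M | 0.040 M | 0.060 M | 0.10 M |
| partner | 0.120 M | 0.120 M | 0.120 M | 0.120 M | 0.120 M |
| capture agent | 5.00 mM | 5.00 mM | 5.00 mM | 5.00 mM | 5.00 mM |
| time | 50 min | 50 min | 50 min | 50 min | 50 min |

    partner → second intermediate (k1 = 0.083 s⁻¹)
    second intermediate + capture agent → trapped intermediate (k2 = 0.82 L mol⁻¹ s⁻¹)
    substrate + open intermediate → side product (k3 = 0.022 L mol⁻¹ s⁻¹)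
    open intermediate + second intermediate → target (k4 = 0.031 L mol⁻¹ s⁻¹)
    substrate → open intermediate (k5 = 0.0089 s⁻¹)
    2 open intermediate → homo product (k6 = 0.019 L mol⁻¹ s⁻¹)

- in percentages every species weighs as the substrate in it: one homo product or side product counts as two
- a doubled species enters its step squared and goes two at a time
- "hardly changes" means that all values lie within two and a half points (for a concentration: within two and a half percent of the largest)
- run time (Wednesday's): 50 min

- [open intermediate] at the end for Wednesday's, Thursday's, Tuesday's, Friday's, Monday's, in this order
- the course of these numbers from the first flask to the last (falls, then rises / hardly changes / rises all the way / falls all the way / rises, then falls)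

- Wednesday's and Thursday's are neighbours in the row: they charge 0.020 M and 0.030 M of substrate, with equal partner and capture agent. The reckoning below follows these two flasks side by side.
- In Wednesday's, partner has a half-life of 0.14 min and substrate one of 1.3 min, so second intermediate stands ready before the open intermediate builds up.
- Capture agent consumes second intermediate at 0.00410 s⁻¹ per unit of it, which is faster than the 9.30 × 10⁻⁴ s⁻¹ that open intermediate can reach in Thursday's charge. The reckoning therefore debits the full 5.00 mM of capture agent from the second intermediate.
- First round: if every substrate became target, second intermediate would end at 0.0950 M in Wednesday's and 0.0850 M in Thursday's.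
- Second round: those amounts go back in. Each open intermediate passes to target at the target constant times second intermediate, to homo product at twice the homo constant times open intermediate, and to side product at the side constant times substrate. With open intermediate and substrate both taken at a rough level of 0.00500 M in Wednesday's and 0.00750 M in Thursday's, the share reaching target is 90.8% in Wednesday's and 85.4% in Thursday's. Second intermediate left is then 0.0968 M and 0.0894 M.
- Late in these two flasks, open intermediate is taken to decay by a pseudo-first-order law. Its tail rate, the target constant times the second intermediate left, is 0.180 min⁻¹ in Wednesday's and 0.166 min⁻¹ in Thursday's.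
- Over the run, tail rate times time comes to 9.01 and 8.31. Thursday's thus has more substrate to start from and a lower tail rate.
- Three corrections complete the estimate. The charge is scaled by the share, substrate's feeding lifts the tail by its constant over (its constant minus the tail rate), and second intermediate stands above its end level while target is still forming, which adds to the decay.
- This gives 2.61 µM for Wednesday's and 6.27 µM for Thursday's.
- The hand reckoning is carried as far as Thursday's. Taking the step from Wednesday's to Thursday's as the pattern for the row, it expects the course rises all the way.
- The forecast gives 2.500 × 10⁻⁶ M, 6.600 × 10⁻⁶ M, 1.400 × 10⁻⁵ M, 3.500 × 10⁻⁵ M and 1.100 × 10⁻⁴ M, with the course rises all the way, saying that a richer flask “makes the tail rise steadily across the series”.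
- The simulation gives 2.55 × 10⁻⁶ M, 6.31 × 10⁻⁶ M, 1.31 × 10⁻⁵ M, 4.08 × 10⁻⁵ M and 1.88 × 10⁻⁴ M, so the course rises all the way. Wednesday's second intermediate stands at 0.0971 M at 50.0 min. Wednesday's open intermediate stands at 2.34 × 10⁻⁴ M at 25.0 min, and the tail rate carries that over the remaining 25.0 min to 2.59 × 10⁻⁶ M, where the flask stands at 2.55 × 10⁻⁶ M.

The numbers of this flask were chosen freely; no experiment stands behind them.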